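The target in the east flask stops climbing well short of what its charge seems to allow, and that gap is worth a number before more starting material goes in.

| flask | starting material | second substrate | solid reagent | temperature | remark | time |
|---|---|---|---|---|---|---|
| east | 0.40 M | 0.40 M | 0.40 M | 35 °C | the very flask that is asked about, followed so far |  |
| south-east | 0.40 M | 0.40 M | 0.27 M | 35 °C | run made earlier |  |
| flask | 0.40 M | 0.400 M | 0.400 M | 35 °C |  | 12 h |

| run | time / min | target / % |
|---|---|---|
| east | 150 | 63.5 |
| east | 300 | 64.1 |
| east | 480 | 63.4 |
| east | 600 | 63.0 |
| east | 720 | 62.9 |
| south-east | 1.33 | 0 |
| south-east | 4.00 | 1.4 |
| south-east | 8.00 | 2.2 |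
| south-east | 12.0 | 4.8 |
| south-east | 15.0 | 5.6 |

(each reading ± 0.5 percentage points)

- Saturday's: at 12 h take out 90% of the target then present, then wait 12 h
- Sunday's: change nothing and wait 12 h more
- Monday's: at 12 h raise the temperature by 15 K, then wait 12 h
- Tuesday's: at 12 h add starting material, 50.0% of the amount charged, then wait 12 h

- solid, in amounts per volume of the solution: solid reagent
- what is taken out of target is counted as made
- at the start none of the solid reagent is in solution
- additions bring no volume worth counting
- the earlier runs do not show what temperature does; that part of a forecast is a guess

1. target, in percent of the starting material first charged, at 12 h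
2. the option that brings most further target ("none" if no option brings more than 2 percentage points) (Saturday's / Sunday's / Monday's / Tuesday's / none)
3. target present, with what was taken out counted in, in percent of the starting material first charged, after Saturday's
4. target present, with what was taken out counted in, in percent of the starting material first charged, after Monday's

The bench rule says that the limiting reagent sets the yield: target stands at the smaller charge over the starting material. For the east flask that allows 100%, yet its readings, with the curve replaced by their mean 63.4%, reach 0.634 of that allowance, so the rule stops working here. The south-east run ends at 15.0 min with 5.6%, before any flat stretch, and says nothing on this point.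

Suppose the stall is a balance, though a reagent lost on a side path can't be excluded:

stall quotient = target / (starting material left × solid reagent outside target) = 11.8 /M

This stall quotient, an apparent equilibrium constant, takes the mean for the curve. The error of doing so shows in the lowest and highest flat readings, which give 11.4 /M and 12.4 /M.

The reading at 720 min, 62.9%, stands for the flask now. The readings sink by 1.2 percentage points from 300 min, more than the scatter, so waiting promises no gain. This reckoning holds the quotient for the two options that take out or add material:

starting material left = 0.146 M, target kept on Saturday's = 0.0254 M

target formed again on Saturday's = 0.0610 M, so 15 points and 78.6% in all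

gain on Tuesday's = 14 points

Saturday's comes out ahead of Tuesday's. The quotient was read at 35 °C and gives no number for Monday's.

The forecast says 63% now, 77% after Saturday's, where this reckoning has 78.6%, and 56% after Monday's, names Saturday's, and holds that “Heating an exothermic addition would probably lower K”.

The flask stands at 62.8% at 12 h. Saturday's brings most, 14 points, with 76.4% in all against the 78.6% reckoned here. Tuesday's brings 10 points, Sunday's −2.3 points and Monday's −28 points, ending at 34.5%.

    solid reagent ⇌ partner, rate k1*(cs1 - [partner]) while solid is left; crystals form when [partner] > cs1 (solubility = 0.140 M, k = 0.0315 /min)
    target → over-reaction product (k = 6.47 × 10⁻⁵ /min, Ea = 99.0 kJ/mol)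
    second substrate + partner ⇌ second product (K = 3.24 /M, k = 1.07 /M/min, Ea = 49.0 kJ/mol, ΔH = −3.00 kJ/mol)
    starting material + partner ⇌ target (K = 27.2 /M, k = 0.404 /M/min, Ea = 65.0 kJ/mol, ΔH = −83.0 kJ/mol)
    (constants at 35 °C)

The neighbouring flask has the same charges but 0.10 M of solid reagent. The bench rule allows it 25.0%, while the stall quotient 11.8 /M, solved for the smaller charge, gives 19.8%. That flask stands at 19.1% at 12 h, with 80.0% of its starting material still there.

The earlier runs and the new flask are calculated with constants of no real substance, noise included.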